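## Structural features

The target is a germacrane-type ten-membered carbocycle (C1–C10) cis-fused across C6–C7 to an α-methylene-γ-butyrolactone (O6–C12(=O)–C11(=C13H2)–C7). Seven contiguous stereocentres run from C3 to C9: a cis trisubstituted epoxide C3–C4 (methyl C15 on C4) next to the C2 ketone, acetates at C5 and C8, the lactone oxygen at C6, the side-chain carbon at C7 and an (R)-2-methylbutanoate at C9. In ring terms O5/O6, C11/O8 and O8/O9 are trans, O6/C11 is cis and the epoxide oxygen is trans to O5; the four oxygens on C5, C6, C8 and C9 are therefore related by a twofold axis through C2 and C7. On the other side of C2 the ring carries an exocyclic methylene C10=C14 that is β,γ to the ketone. Fragile groups are the Michael-accepting methylene lactone, the epoxy ketone, the β,γ-unsaturated ketone (easily conjugated) and three base-labile esters, one of them allylic. The real difficulty is not the ring but the ordered, stereocontrolled placing of eight oxygen functions on a flexible medium ring, and telling apart two ketone positions (C2, C7) and two ring flanks that begin as equivalents. The key step exploits the 1,6 relation of C2 and C7 with C15 (on C4) and C14 (on C10) placed symmetrically about the C2···C7 axis: joining C2 to C7 gives the carbon pattern of a 2,7-dimethyl bicyclo[4.4.0] system, so the ring can arise by cutting a fusion alkene.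

## Logic of the disconnections

27 ⇒ 25 (through 26). The C11=C13 double bond is traced to a C13–N bond. The methylene lactone is the strongest electrophile in the molecule and cannot coexist with the peroxide anion needed for the epoxy ketone, so it is carried masked. Demand: the final elimination must use a base too weak to move C10=C14 into conjugation.

25 ⇒ 24 ⇒ 22 (through 23). The acetyl C–O bond at O5 and the C3–O/C4–O bonds of the epoxide are cut; the enone 23 in turn is the ring-opened form of a C4–C5 epoxide. This ties C5 to an earlier catalyst-controlled epoxide and lets O5–H steer the new epoxide, removing two stereocentres. Demand: C2 must be the only ketone, C1 must carry no leaving group, and the facial selectivity must follow O5.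

22 ⇒ 21 ⇒ 20. The C2 carbonyl is taken back to a silyl-protected carbinol. C2 must be non-enolisable while strong base is used and while C10=C14 is made. Demand: a late oxidation that tolerates everything else.

20 ⇒ 19 ⇒ 17 + 18. The acyl C–O bonds at O8 and O9 are cut, which gives a trans diol and the one purchased chiral acid. Demand: site selection between two secondary hydroxyls.

17 ⇒ 16. C10=C14 and O9–H are traced to a C9–C10 epoxide (the C10–O bond is re-formed). C9 then comes from the same epoxidation as C5. Demand: proton loss from C14 and not C1, a free O8–H to deliver the promoter, and an untouched C4–C5 epoxide.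

16 ⇒ 15 ⇒ 13 (through 14). The C11–C13 bond is cut, leaving a plain saturated lactone. Demand: lactone enolate chemistry with no ketone and no free hydroxyl present.

13 ⇒ 12 ⇒ 11 ⇒ 10. Two silyl O–Si bonds are removed and the C2 carbinol returns to the ketone. This is the price of the two demands above.

10 ⇒ 9. The C7–H and C11–H bonds are removed, so the C7 stereocentre becomes a planar alkene carbon. Demand: hydrogen delivery from the face of O8–H.

9 ⇒ 7 (through 8). C7=C11 and O6–C12 are cut, removing a two-carbon unit and restoring a C2-symmetric dihydroxy diketone. This is the point where the two flanks become different. Demand: one acylation only; only the ketone with the α-hydroxyl can close.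

7 ⇒ 6 ⇒ 5. The C6–O and C8–O bonds are cut. Demand: reaction at C7 and not C2, with the correct absolute sense and without ring-opening of the neighbouring epoxides.

5 ⇒ 4. Four C–O bonds of two epoxides are removed, giving an achiral, symmetric diene-dione. Demand: the same enantioface choice twice.

4 ⇒ 2 (through 3). Both carbonyl oxygens are removed and C2 is joined to C7. The ten-membered ring becomes two fused six-membered rings with a central alkene. Demand: cleavage of the tetrasubstituted alkene only.

2 ⇒ 1. Four C–H bonds are removed to reach a commodity arene. Demand: reduction of both rings with the methyl groups left on alkene carbons.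

## Other disconnections considered

Alternative 1: The cut is again C2–C7, together with C7–C11. In the forward step a C2 alkoxy radical on a bicyclic precursor fragments, and the C7 radical closes 5-exo-dig onto a tethered alkyne to give A1, the ten-membered epoxy ketone with the lactone at orthoester level. In its favour, ring expansion and the C7–C11 bond come in one operation, and the centres at C3–C6, C8 and C9 can be set on a rigid bicycle; on stereocontrol this is better than the chosen plan, which works on the flexible ring. Against it, the precursor must already carry an epoxide, two esters, the tether and most stereocentres, so the length moves in front of the key step. The C7 radical sits between two acyloxy-bearing carbons, the β-scission must favour C2–C7 over C2–C1 and C2–C3, and A1 still needs C10=C14 to be made from a CH2O–silyl group. Comparison: both plans break the same bond. The chosen plan does it in two polar steps on a hydrocarbon with no stereochemical issue, then pays with 18 steps of functionalisation; Alternative 1 is shorter after the ring is formed and equal in that neither forms a ring C–C bond, but it has no cheap symmetric entry.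

Alternative 2: The cuts are C1–C2 and C7–C8. Thermal [6+4] cycloaddition of A2 (tropone) with A3 ((E)-1-acetoxy-3-methylbuta-1,3-diene) gives the exo adduct A4. In its favour, two ring C–C bonds and the relative configuration at C2, C7 and C8 are set in one convergent step from two small achiral partners, with O8 and C14 in place; in bond-forming efficiency it is better than the chosen plan. Against it, the bridging carbon is bonded to both C2 and C7, so the C2–C11 bond must later be cut and C2 oxidised; C15 is missing; the triene C3–C6 must be turned into one epoxide and two C–O centres; and a single enantiomer needs a chiral catalyst or a resolution, with [4+2] addition as a competitor. Comparison: a stereospecific pericyclic step against an oxidative cleavage that creates no stereocentre. Ring construction is equal or better, but the bridge cleavage and the missing methyl should make the later stages longer than in the chosen plan, where all fifteen ring and methyl carbons are correct after step 2.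

Alternative 3: The cuts are the C2–O and C5–O bonds. Photosensitised singlet oxygen adds [4+2] across the ring (2Z,4Z)-diene to give the endoperoxide A5, which base could open to the same γ-hydroxy enone array as 23. In its favour, two oxygens and the Z C3=C4 alkene arrive in one mild step, and the C2 ketone is created late; that would remove the protecting-group detour of steps 9, 10, 16 and 17, a point on which it is better than the chosen plan. It is equal in that both routes pass through the γ-hydroxy enone before the epoxide. Against it, it is a functional-group step and builds no skeleton; it needs the fully substituted ring diene, which is hard to reach; ene reactions at C10=C14 or C15 compete; and C5 would be set by substrate facial bias, not by a chiral catalyst. Comparison: complementary to, not a replacement for, the chosen ring construction.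

Key step: step 2

Remark on numbering: atom numbers follow the target (ring C1–C10, lactone C11–C13, C14 on C10, C15 on C4).

Remark on the key-step product: both methyl-bearing alkene carbons of the cleavage product are β to the same carbonyl, so its correct name is 3,9-dimethylcyclodeca-3,8-diene-1,6-dione; the locants 4,9 would describe the isomer from 2,6-dimethylnaphthalene.

Remark on stereocentres of no consequence: the C2 carbinol (12–21) and C11 (15–26) are carried as epimer mixtures; both centres are erased later (steps 17 and 20).

Step 1
Reactants: 1 2,7-dimethylnaphthalene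
Product: 2 2,7-dimethyl-1,4,5,8-tetrahydronaphthalene
Conditions: Li, liquid NH3, t-BuOH, THF, −78 → −33 °C; NH4Cl
Reagents that add atoms: none
Why: Birch reduction; each ring takes up two electrons and two protons at its unsubstituted 1,4-positions, so the methyl groups stay on trisubstituted alkenes and the fusion carbons become the tetrasubstituted alkene.

Step 2
Reactants: 2 2,7-dimethyl-1,4,5,8-tetrahydronaphthalene
Product: 4 (3Z,8Z)-3,9-dimethylcyclodeca-3,8-diene-1,6-dione, via ozonide 3 (not isolated)
Conditions: O3 (1.0 equiv, titrated CH2Cl2 solution), CH2Cl2, −78 °C; then Me2S, −78 °C → rt; buffered isolation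
Reagents that add atoms: ozone, O=[O+][O-]
Why: Ozone adds as a 1,3-dipole; the primary ozonide cycloreverts to a ketone and a carbonyl oxide that remain tethered and recombine to ozonide 3, which dimethyl sulfide reduces to the two ketones. The closest known reaction type is the oxidative cleavage of the central alkene of isotetralins and 9,10-octalins to cyclodecane-1,6-diones. The ten-membered ring is not closed by bond formation: it is uncovered when the fusion bond C2–C7 is cut, so no ring-closure mode applies. No stereocentre is formed, and the two remaining alkenes keep the Z geometry they had in the six-membered rings. The step needs chemoselectivity for the tetrasubstituted alkene over the two trisubstituted ones; ozone is electrophilic, its rate rises with alkyl substitution, and one equivalent added cold as a titrated solution limits over-oxidation. Neutral work-up is required because 4 is a doubly β,γ-unsaturated 1,6-diketone that can isomerise or close by transannular aldol reaction with acid or base.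

Step 3
Reactants: 4 (3Z,8Z)-3,9-dimethylcyclodeca-3,8-diene-1,6-dione
Product: 5 (4R,5S,9S,10R)-4,5:9,10-diepoxy-4,10-dimethylcyclodecane-2,7-dione (C2-symmetric)
Conditions: ent-Shi ketone (L-fructose-derived, 0.6 equiv), KHSO5 (as Oxone), K2CO3, Bu4NHSO4, MeCN–(MeO)2CH2–aq. Na2B4O7/Na2EDTA, pH ≈ 9.5, −5 °C
Reagents that add atoms: potassium peroxymonosulfate, [K+].[O-]S(=O)(=O)OO
Why: Shi epoxidation; the chiral dioxirane epoxidises both trisubstituted alkenes through the spiro transition state, and by analogy with 1-substituted cycloalkenes the L-series ketone should give the (4R,5S,9S,10R) isomer, the doubled event raising the enantiomeric purity while the meso isomer is separable. The twofold axis runs through C2 and C7, so neither carbonyl carbon becomes a stereocentre, and the two quaternary epoxide carbons now shield C2.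

Step 4
Reactants: 5 bis-epoxide dione
Product: 6 (4R,5S,6S,8S,9S,10R)-6,8-bis(anilinooxy)-4,5:9,10-diepoxy-4,10-dimethylcyclodecane-2,7-dione
Conditions: D-proline (30 mol%), PhNO (2.4 equiv, slow addition), DMSO, 0 °C → rt
Reagents that add atoms: nitrosobenzene, O=Nc1ccccc1
Why: Proline-catalysed α-aminoxylation (O-selective nitroso aldol through the enamine), run on both α-carbons of one ketone; only C7, whose α-carbons have tertiary and not quaternary neighbours, should condense with the catalyst. D-Proline sets both new centres as S (O6 and O8 trans to the neighbouring epoxide oxygens), the sense also favoured by peripheral attack on the conformer with H5 or H9 in the enamine plane.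

Step 5
Reactants: 6 bis(anilinooxy) ketone
Product: 7 (4R,5S,6S,8S,9S,10R)-4,5:9,10-diepoxy-6,8-dihydroxy-4,10-dimethylcyclodecane-2,7-dione
Conditions: H2 (1 atm), Pd/C, EtOAc, rt
Reagents that add atoms: none
Why: Hydrogenolysis of the weak N–O bonds under neutral conditions gives the C2-symmetric α,α′-dihydroxy ketone and leaves ketones and trisubstituted epoxides alone.

Step 6
Reactants: 7 dihydroxy ketone
Product: 9 (4R,5S,6R,8R,9S,10R)-4,5:9,10-diepoxy-8-hydroxy-2-oxogermacr-7(11)-en-12,6-olide (butenolide), via ester ylide 8 (not isolated)
Conditions: Ph3P=C=C=O (1.05 equiv, slow addition), toluene, 90 °C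
Reagents that add atoms: (triphenylphosphoranylidene)ketene, O=C=C=P(c1ccccc1)(c1ccccc1)c1ccccc1
Why: Bestmann ylide lactone annulation; a hydroxyl adds to the ketenylidene ylide to give ester ylide 8, which closes onto the neighbouring C7 ketone by intramolecular Wittig olefination (C7=C11). The two hydroxyls are homotopic, so one product results; this single acylation is what distinguishes the two flanks.

Step 7
Reactants: 9 butenolide
Product: 10 (4R,5S,6R,7R,8R,9S,10R)-4,5:9,10-diepoxy-8-hydroxy-2-oxogermacran-12,6-olide (cis-fused lactone)
Conditions: [Ir(cod)(PCy3)(py)]PF6 (5 mol%), H2 (1 atm), CH2Cl2, 0 °C → rt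
Reagents that add atoms: none
Why: Hydroxyl-directed hydrogenation; O8–H and H6 lie on the same peripheral face of the butenolide, so hydrogen is delivered to C7 syn to O8, giving the cis-fused lactone (7R) with C11 trans to O8.

Step 8
Reactants: 10 cis-fused hydroxy lactone
Product: 11 8-O-triethylsilyl ether of 10
Conditions: Et3SiCl, imidazole, DMF, 0 °C
Reagents that add atoms: chlorotriethylsilane, CC[Si](Cl)(CC)CC
Why: Silylation of the only hydroxyl; in step 11 it keeps an alkoxide from forming beside the lactone (translactonisation) and beside the C9–C10 epoxide (Payne shift).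

Step 9
Reactants: 11 silyl ether ketone
Product: 12 (2RS)-2-hydroxy analogue of 11 (C2 carbinol)
Conditions: NaBH4, CeCl3·7H2O, MeOH, −40 °C
Reagents that add atoms: none
Why: Luche reduction of the only ketone; C2 must be non-enolisable before strong base is used and before the C9–C10 epoxide is opened, and the new centre is erased in step 17.

Step 10
Reactants: 12 C2 carbinol
Product: 13 2-O-tert-butyldimethylsilyl, 8-O-triethylsilyl bis-ether
Conditions: t-BuMe2SiCl, imidazole, DMAP (cat.), DMF, rt
Reagents that add atoms: tert-butylchlorodimethylsilane, CC(C)(C)[Si](C)(C)Cl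
Why: Standard silylation of the secondary C2 carbinol with a group that survives later removal of the triethylsilyl ether.

Step 11
Reactants: 13 bis-silyl ether lactone
Product: 15 (11RS)-13-(dimethylamino)-11,13-dihydro lactone (Mannich base) of 13, via lithium enolate 14 (not isolated)
Conditions: LiN(iPr)2, THF, −78 °C; then Me2N=CH2+ I−, −78 → 0 °C
Reagents that add atoms: N,N-dimethylmethyleneiminium iodide (Eschenmoser's salt), C=[N+](C)C.[I-]
Why: Lactone enolate Mannich reaction installs C13 as an aminomethyl group, a masked exocyclic methylene that tolerates the peroxide anion of step 18; no ketone or free hydroxyl is present.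

Step 12
Reactants: 15 Mannich base bis-silyl ether
Product: 16 8-hydroxy compound (2-O-tert-butyldimethylsilyl ether retained)
Conditions: HF·pyridine, pyridine, THF, 0 °C
Reagents that add atoms: none
Why: The triethylsilyl ether is cleaved much faster than the tert-butyldimethylsilyl ether by buffered fluoride, freeing O8–H as the handle for step 13.

Step 13
Reactants: 16 2,3-epoxy alcohol (O8–H beside the C9–C10 epoxide)
Product: 17 (8R,9R)-8,9-dihydroxy-10(14)-ene (exocyclic methylene), C4–C5 epoxide retained
Conditions: Ti(OiPr)4 (2 equiv), CH2Cl2, rt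
Reagents that add atoms: none
Why: Titanium-alkoxide-mediated isomerisation of a 2,3-epoxy alcohol to an ene-diol; the metal bound to O8 activates the adjacent epoxide, the tertiary C10–O bond breaks and a C14 proton is removed syn, giving C10=C14 with O9 retained. The C4–C5 epoxide has no free hydroxyl beside it, and the silyl ether at C2 removes the acidic C1–H that would direct elimination into the ring.

Step 14
Reactants: 17 8,9-diol; 18 (R)-2-methylbutanoic acid
Product: 19 9-O-[(2R)-2-methylbutanoyl] ester of 17 (O8–H free)
Conditions: 18 (1.1 equiv), DCC, DMAP (cat.), CH2Cl2, −20 °C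
Reagents that add atoms: none
Why: Steglich esterification at the less hindered, allylic O9–H (one sp2 neighbour) in preference to O8–H, which stands beside the ring-fusion carbon.

Step 15
Reactants: 19 C9 ester
Product: 20 8-O-acetyl-9-O-[(2R)-2-methylbutanoyl] compound
Conditions: Ac2O, pyridine, DMAP (cat.), CH2Cl2, 0 °C
Reagents that add atoms: acetic anhydride, CC(=O)OC(C)=O
Why: Acetylation of the remaining secondary hydroxyl.

Step 16
Reactants: 20 diester silyl ether
Product: 21 (2RS)-2-hydroxy compound
Conditions: HF·pyridine, pyridine, THF, 0 °C → rt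
Reagents that add atoms: none
Why: Fluoride cleavage of the C2 silyl ether; esters, the epoxide and the tertiary amine are stable to buffered HF·pyridine.

Step 17
Reactants: 21 C2 carbinol
Product: 22 2-oxo compound (β,γ-epoxy and β,γ-unsaturated ketone)
Conditions: Dess–Martin periodinane, NaHCO3, CH2Cl2, 0 °C
Reagents that add atoms: none
Why: Dess–Martin oxidation under buffered, non-basic conditions restores the C2 ketone without moving the exocyclic alkene.

Step 18
Reactants: 22 β,γ-epoxy ketone
Product: 24 (3R,4R,5S)-3,4-epoxy-5-hydroxy-2-oxo compound, via hydroxy enone 23 (not isolated)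
Conditions: Et3N, CH2Cl2, 0 °C; then t-BuOOLi (from t-BuOOH and n-BuLi), THF, −40 → −20 °C
Reagents that add atoms: tert-butyl hydroperoxide, CC(C)(C)OO
Why: E1cB opening; the C2 enolate formed at C3 expels the tertiary C4–O bond and gives the (Z)-γ-hydroxy enone 23 with O5 retained, the regiochemistry being fixed because C2 is the only ketone and C1 has no leaving group. Weitz–Scheffer epoxidation then adds the peroxide to C4 from the peripheral face that carries the lithium alkoxide O5 (H5 in the enone plane to avoid allylic 1,3-strain), which should place the new cis-epoxide trans to O5 in the ring sense; the weakly basic peroxide limits migration of C10=C14.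

Step 19
Reactants: 24 epoxy hydroxy ketone
Product: 25 5-O-acetyl compound (Mannich base of the target)
Conditions: Ac2O, pyridine, DMAP (cat.), 0 °C
Reagents that add atoms: acetic anhydride, CC(=O)OC(C)=O
Why: Acetylation of O5–H completes the ester pattern.

Step 20
Reactants: 25 Mannich base
Product: 27 CNP0256300.1 (target), via ammonium iodide 26 (not isolated)
Conditions: MeI, MeCN, rt; then NaHCO3 (aq), EtOAc, rt
Reagents that add atoms: none
Why: Quaternisation of the amine and mild β-elimination of trimethylamine (Hofmann-type) release the α-methylene lactone as the last operation, after all nucleophilic and basic reagents have been used.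

## Compound list

1 | 2,7-dimethylnaphthalene | Cc1ccc2ccc(C)cc2c1 | starting material
2 | 2,7-dimethyl-1,4,5,8-tetrahydronaphthalene | CC1=CCC2=C(C1)CC(C)=CC2 | intermediate
3 | ozonide (1,2,4-trioxolane) across the former fusion carbons of 2 | CC1=CCC2(OOC3(C1)O2)CC=C(C)C3 | intermediate
4 | (3Z,8Z)-3,9-dimethylcyclodeca-3,8-diene-1,6-dione (ketones = C2, C7; alkenes = C4=C5, C9=C10) | O=C1C/C(C)=C\CC(=O)C/C=C(/C)C1 | intermediate
5 | (4R,5S,9S,10R)-4,5:9,10-diepoxy-4,10-dimethylcyclodecane-2,7-dione | C1C(=O)C[C@@]2(C)O[C@H]2CC(=O)C[C@@H]3O[C@@]31C | intermediate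
6 | (4R,5S,6S,8S,9S,10R)-6,8-bis(anilinooxy) derivative of 5 | C1C(=O)C[C@@]2(C)O[C@H]2[C@H](ONc3ccccc3)C(=O)[C@@H](ONc3ccccc3)[C@@H]4O[C@@]41C | intermediate
7 | (4R,5S,6S,8S,9S,10R)-6,8-dihydroxy derivative of 5 | C1C(=O)C[C@@]2(C)O[C@H]2[C@H](O)C(=O)[C@@H](O)[C@@H]3O[C@@]31C | intermediate
8 | O6-[(triphenylphosphoranylidene)acetyl] ester of 7 | C1C(=O)C[C@@]2(C)O[C@H]2[C@H](OC(=O)C=P(c3ccccc3)(c3ccccc3)c3ccccc3)C(=O)[C@@H](O)[C@@H]4O[C@@]41C | intermediate
9 | (4R,5S,6R,8R,9S,10R)-4,5:9,10-diepoxy-8-hydroxy-2-oxogermacr-7(11)-en-12,6-olide | C1C(=O)C[C@@]2(C)O[C@H]2[C@@H]5OC(=O)C=C5[C@@H](O)[C@@H]3O[C@@]31C | intermediate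
10 | (4R,5S,6R,7R,8R,9S,10R)-4,5:9,10-diepoxy-8-hydroxy-2-oxogermacran-12,6-olide | C1C(=O)C[C@@]2(C)O[C@H]2[C@@H]5OC(=O)C[C@@H]5[C@@H](O)[C@@H]3O[C@@]31C | intermediate
11 | 8-O-triethylsilyl ether of 10 | C1C(=O)C[C@@]2(C)O[C@H]2[C@@H]5OC(=O)C[C@@H]5[C@@H](O[Si](CC)(CC)CC)[C@@H]3O[C@@]31C | intermediate
12 | (2RS)-2-hydroxy analogue of 11 | C1C(O)C[C@@]2(C)O[C@H]2[C@@H]5OC(=O)C[C@@H]5[C@@H](O[Si](CC)(CC)CC)[C@@H]3O[C@@]31C | intermediate
13 | 2-O-tert-butyldimethylsilyl ether of 12 | C1C(O[Si](C)(C)C(C)(C)C)C[C@@]2(C)O[C@H]2[C@@H]5OC(=O)C[C@@H]5[C@@H](O[Si](CC)(CC)CC)[C@@H]3O[C@@]31C | intermediate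
14 | lithium enolate of lactone 13 | C1C(O[Si](C)(C)C(C)(C)C)C[C@@]2(C)O[C@H]2[C@@H]5OC(O[Li])=C[C@@H]5[C@@H](O[Si](CC)(CC)CC)[C@@H]3O[C@@]31C | intermediate
15 | (11RS)-13-(dimethylamino) Mannich base of 13 | C1C(O[Si](C)(C)C(C)(C)C)C[C@@]2(C)O[C@H]2[C@@H]5OC(=O)C(CN(C)C)[C@@H]5[C@@H](O[Si](CC)(CC)CC)[C@@H]3O[C@@]31C | intermediate
16 | 8-hydroxy Mannich base (2-O-silyl retained) | C1C(O[Si](C)(C)C(C)(C)C)C[C@@]2(C)O[C@H]2[C@@H]5OC(=O)C(CN(C)C)[C@@H]5[C@@H](O)[C@@H]3O[C@@]31C | intermediate
17 | (8R,9R)-8,9-dihydroxy-10(14)-ene, 4,5-epoxide retained | C1C(O[Si](C)(C)C(C)(C)C)C[C@@]2(C)O[C@H]2[C@@H]5OC(=O)C(CN(C)C)[C@@H]5[C@@H](O)[C@H](O)C1=C | intermediate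
18 | (R)-2-methylbutanoic acid | CC[C@@H](C)C(=O)O | starting material
19 | 9-O-[(2R)-2-methylbutanoyl] ester of 17 | C1C(O[Si](C)(C)C(C)(C)C)C[C@@]2(C)O[C@H]2[C@@H]5OC(=O)C(CN(C)C)[C@@H]5[C@@H](O)[C@H](OC(=O)[C@H](C)CC)C1=C | intermediate
20 | 8-O-acetyl derivative of 19 | C1C(O[Si](C)(C)C(C)(C)C)C[C@@]2(C)O[C@H]2[C@@H]5OC(=O)C(CN(C)C)[C@@H]5[C@@H](OC(C)=O)[C@H](OC(=O)[C@H](C)CC)C1=C | intermediate
21 | (2RS)-2-hydroxy compound from 20 | C1C(O)C[C@@]2(C)O[C@H]2[C@@H]5OC(=O)C(CN(C)C)[C@@H]5[C@@H](OC(C)=O)[C@H](OC(=O)[C@H](C)CC)C1=C | intermediate
22 | 2-oxo-4,5-epoxy compound | C1C(=O)C[C@@]2(C)O[C@H]2[C@@H]5OC(=O)C(CN(C)C)[C@@H]5[C@@H](OC(C)=O)[C@H](OC(=O)[C@H](C)CC)C1=C | intermediate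
23 | (3Z)-5-hydroxy-2-oxo-3-ene (γ-hydroxy enone, O5 up as in the target) | C1C(=O)/C=C(C)\[C@@H](O)[C@@H]5OC(=O)C(CN(C)C)[C@@H]5[C@@H](OC(C)=O)[C@H](OC(=O)[C@H](C)CC)C1=C | intermediate
24 | (3R,4R,5S)-3,4-epoxy-5-hydroxy-2-oxo compound | C1C(=O)[C@@H]2O[C@]2(C)[C@@H](O)[C@@H]5OC(=O)C(CN(C)C)[C@@H]5[C@@H](OC(C)=O)[C@H](OC(=O)[C@H](C)CC)C1=C | intermediate
25 | 5-O-acetyl derivative of 24 (13-dimethylamino-11,13-dihydro target) | C1C(=O)[C@@H]2O[C@]2(C)[C@@H](OC(C)=O)[C@@H]5OC(=O)C(CN(C)C)[C@@H]5[C@@H](OC(C)=O)[C@H](OC(=O)[C@H](C)CC)C1=C | intermediate
26 | trimethylammonium iodide of 25 | C1C(=O)[C@@H]2O[C@]2(C)[C@@H](OC(C)=O)[C@@H]5OC(=O)C(C[N+](C)(C)C)[C@@H]5[C@@H](OC(C)=O)[C@H](OC(=O)[C@H](C)CC)C1=C.[I-] | intermediate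
27 | CNP0256300.1: (3R,4R,5S,6R,7R,8R,9R)-5,8-diacetoxy-3,4-epoxy-9-[(2R)-2-methylbutanoyloxy]-2-oxogermacra-10(14),11(13)-dien-12,6-olide | C=C1C(=O)O[C@@H]2[C@H]1[C@@H](OC(C)=O)[C@H](OC(=O)[C@H](C)CC)C(=C)CC(=O)[C@@H]1O[C@]1(C)[C@H]2OC(C)=O | target

## Step count and least certain steps

Total: 20 steps. Longest linear sequence: 20 steps (1 → 27); acid 18 enters at step 14.

Step 4 (most doubtful). The C7 enamine lies next to two epoxides and can expel the C5–O or C9–O bond (ring-opening by β-elimination) faster than it is oxidised; the amine catalyst can also start enolisation at C2. Fallback, from 5 back to 7: kinetic deprotonation on the less hindered C7 side with LiN(iPr)2 in the presence of Me3SiCl at −100 °C, so that the enolate is silylated as it forms, gives the trimethylsilyl enol ether F4. Rubottom oxidation with dimethyldioxirane under neutral conditions and mild desilylation give the 6-hydroxy ketone F5 (oxygen delivered from the peripheral face, trans to O5). Repeating the enol silane formation on the other side (bis-silyl compound F6) and the oxidation gives 7.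

Step 18. The base may move C10=C14 into conjugation, the amine may be lost by retro-Michael reaction, and the directing effect of O5 may not control the face of attack. Fallback, from 23 back to 24: a catalyst-controlled enone epoxidation with La(OiPr)3, the matching BINOL enantiomer, Ph3As=O and t-BuOOH in THF over molecular sieves, which is close to neutral and sets the face by reagent and not by substrate; this adds no new compound (F0).

Step 13. Proton loss may occur from C1 and give the endocyclic alkene, and the titanium alkoxide at O8 may trigger lactone migration from O6 to O8. Fallback, from 16 back to 17: Ti(OiPr)4-mediated opening of the epoxy alcohol at the tertiary carbon C10 with benzeneselenol gives the hydroxy selenide F7; oxidation with NaIO4 and selenoxide syn-elimination, which avoids the carbinol carbon C9, gives 17.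

Step 3. At the pH needed for catalyst turnover, 4 may undergo alkene migration into conjugation or transannular aldol closure before it is epoxidised. Fallback, from 4 back to 5: reduce both ketones (NaBH4, CeCl3·7H2O) to the diene-diol F2, carry out the same double epoxidation on this base-stable substrate to the bis-epoxy diol F3, and re-oxidise both carbinols with Dess–Martin periodinane to 5.

Step 14. Acylation may not distinguish O9–H from O8–H, and acyl migration between them is possible. Fallback, from 17 back to 20 (19 is bypassed): silylate the less hindered O9–H with Et3SiCl at −78 °C to the mono-silyl ether F8, acetylate O8 to F9, remove the silyl group with buffered HF·pyridine to the 9-hydroxy 8-acetate F10, and esterify O9 with 18 (DCC, DMAP) to reach 20.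

Step 2 (key step). Over-oxidation of the trisubstituted alkenes by excess ozone, or isomerisation and transannular aldol closure of 4 during work-up, would lower the return. Fallback, from 2 back to 4: one equivalent of mCPBA epoxidises the most electron-rich central alkene to the 4a,8a-epoxide F1, and periodic acid (H5IO6) in aqueous THF opens and cleaves it to 4.

## Further compounds

F1 | step 2 | 4a,8a-epoxy-2,7-dimethyl-1,4,4a,5,8,8a-hexahydronaphthalene | CC1=CCC23CC=C(C)CC2(C1)O3
F2 | step 3 | (3Z,8Z)-3,9-dimethylcyclodeca-3,8-diene-1,6-diol (cis/trans mixture) | OC1C/C(C)=C\CC(O)C/C=C(/C)C1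
F3 | step 3 | (4R,5S,9S,10R)-4,5:9,10-diepoxy-4,10-dimethylcyclodecane-2,7-diol | C1C(O)C[C@@]2(C)O[C@H]2CC(O)C[C@@H]3O[C@@]31C
F4 | step 4 | C7 trimethylsilyl enol ether (C6=C7) of 5 | C1C(=O)C[C@@]2(C)O[C@H]2/C=C(O[Si](C)(C)C)\C[C@@H]3O[C@@]31C
F5 | step 4 | (6S)-6-hydroxy derivative of 5 | C1C(=O)C[C@@]2(C)O[C@H]2[C@H](O)C(=O)C[C@@H]3O[C@@]31C
F6 | step 4 | 6-O-trimethylsilyl C7 trimethylsilyl enol ether (C7=C8) of F5 | C1C(=O)C[C@@]2(C)O[C@H]2[C@H](O[Si](C)(C)C)C(O[Si](C)(C)C)=C[C@@H]3O[C@@]31C
F7 | step 13 | 8,9-dihydroxy-10-(phenylselanyl) compound from 16 | C1C(O[Si](C)(C)C(C)(C)C)C[C@@]2(C)O[C@H]2[C@@H]5OC(=O)C(CN(C)C)[C@@H]5[C@@H](O)[C@H](O)[C@@]1(C)[Se]c6ccccc6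
F8 | step 14 | 9-O-triethylsilyl ether of 17 | C1C(O[Si](C)(C)C(C)(C)C)C[C@@]2(C)O[C@H]2[C@@H]5OC(=O)C(CN(C)C)[C@@H]5[C@@H](O)[C@H](O[Si](CC)(CC)CC)C1=C
F9 | step 14 | 8-O-acetyl-9-O-triethylsilyl derivative of 17 | C1C(O[Si](C)(C)C(C)(C)C)C[C@@]2(C)O[C@H]2[C@@H]5OC(=O)C(CN(C)C)[C@@H]5[C@@H](OC(C)=O)[C@H](O[Si](CC)(CC)CC)C1=C
F10 | step 14 | 8-O-acetyl-9-hydroxy derivative of 17 | C1C(O[Si](C)(C)C(C)(C)C)C[C@@]2(C)O[C@H]2[C@@H]5OC(=O)C(CN(C)C)[C@@H]5[C@@H](OC(C)=O)[C@H](O)C1=C
F0 | step 18 | none | none
A1 | alternative 1 | ten-membered epoxy ketone with the cyclic diethyl orthoester of the methylene lactone and a silyloxymethyl group on C10 | C=C1C(OCC)(OCC)O[C@@H]2[C@H]1[C@@H](OC(C)=O)[C@H](OC(=O)[C@H](C)CC)[C@@H](CO[Si](C)(C)C(C)(C)C)CC(=O)[C@@H]1O[C@]1(C)[C@H]2OC(C)=O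
A2 | alternative 2 | tropone | O=c1cccccc1
A3 | alternative 2 | (E)-1-acetoxy-3-methylbuta-1,3-diene | CC(=C)/C=C/OC(C)=O
A4 | alternative 2 | exo [6+4] adduct, bicyclo[4.4.1]undecatrienone bridged at C2 and C7 | O=C1[C@@H]2C=CC=C[C@H]1[C@H](OC(C)=O)C=C(C)C2
A5 | alternative 3 | C2–C5 endoperoxide of the ten-membered ring diene | C=C1C(=O)O[C@@H]2[C@H]1[C@@H](OC(C)=O)[C@H](OC(=O)[C@H](C)CC)C(=C)C[C@H]1OO[C@@H]2C(C)=C1
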